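Everything rests on disconnecting the diaryl ether bond between C3 of the catechol ring C and the oxygen on C4 of the para-phenylene ring D (each ring numbered from its bridge carbon). The free hydroxyl on C4 of ring C, ortho to that ether oxygen, marks this bond as one that an oxidative phenol–phenol coupling can make. A single anodic oxidation with zinc work-up forms it, closes the 18-membered ring and sets the catechol pattern from two plain 4-alkylphenols. The substrate is a dibenzofuran bearing a 2-(3,5-dichloro-4-hydroxyphenyl)ethyl arm at C1, a 2-(3,5-dibromo-4-hydroxyphenyl)ethyl arm at C7 and a benzyl ether at O3, chosen so that one hydrogenolysis afterwards removes every halogen and frees the last phenol.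

Key step: step 14

Assumption: the target SMILES carries no stereodescriptor and the molecule has no stereogenic centre, so it is treated as one achiral compound and no step has to set configuration; the Wittig alkenes are carried as E/Z mixtures because both are reduced.

Locants: the dibenzofuran is numbered with the ring oxygen as 5. Ring A (C1–C4) carries the oxygen substituent at C3 and the bay-position arm at C1. Ring B (C6–C9) carries its arm at C7.

Step 1
Reactants: 1 2-bromo-3,5-dimethoxybenzaldehyde; 2 (2-fluoro-4-(methoxycarbonyl)phenyl)boronic acid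
Product: 3 methyl 3-fluoro-4-(2-formyl-4,6-dimethoxyphenyl)benzoate
Conditions: Pd(OAc)2 (cat.), SPhos (cat.), K3PO4, toluene/H2O, 90 °C
Reagents that add atoms: none
Why: Suzuki–Miyaura coupling, in which an SPhos-ligated palladium catalyst should cope with the di-ortho-substituted bromide and the ortho-fluoro boronic acid while phosphate base spares the aldehyde and the methyl ester.

Step 2
Reactants: 3 methyl 3-fluoro-4-(2-formyl-4,6-dimethoxyphenyl)benzoate
Product: 4 methyl 3-fluoro-4-(2-formyl-4,6-dihydroxyphenyl)benzoate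
Conditions: BBr3, CH2Cl2, −78 to 0 °C; H2O
Reagents that add atoms: none
Why: Lewis-acid cleavage of both aryl methyl ethers with boron tribromide, which at or below 0 °C should leave the methyl ester and the aryl fluoride alone and return the aldehyde on aqueous work-up.

Step 3
Reactants: 4 methyl 3-fluoro-4-(2-formyl-4,6-dihydroxyphenyl)benzoate
Product: 6 methyl 3-(benzyloxy)-1-formyldibenzofuran-7-carboxylate, via hydroxydibenzofuran 5 (not isolated)
Conditions: Cs2CO3, DMF, 120 °C; then BnBr, rt
Reagents that add atoms: benzyl bromide, BrCc1ccccc1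
Why: Intramolecular SNAr in which only the phenoxide ortho to the biaryl bond can reach the C–F carbon and close the furan ring, as is established for 2'-fluorobiaryl-2-ols without further activation, followed by Williamson benzylation of the one remaining phenoxide in the same pot.

Step 4
Reactants: 6 methyl 3-(benzyloxy)-1-formyldibenzofuran-7-carboxylate
Product: 7 methyl 3-(benzyloxy)-1-(hydroxymethyl)dibenzofuran-7-carboxylate
Conditions: NaBH4, THF/MeOH, 0 °C
Reagents that add atoms: none
Why: Borohydride reduction, chemoselective for the aldehyde over the aryl methyl ester at low temperature.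

Step 5
Reactants: 7 methyl 3-(benzyloxy)-1-(hydroxymethyl)dibenzofuran-7-carboxylate
Product: 8 {[3-(benzyloxy)-7-(methoxycarbonyl)dibenzofuran-1-yl]methyl}triphenylphosphonium bromide
Conditions: PPh3·HBr, MeCN, reflux
Reagents that add atoms: triphenylphosphine hydrobromide, [Br-].c1ccc(cc1)[PH+](c1ccccc1)c1ccccc1
Why: Direct conversion of a benzylic alcohol into its phosphonium salt by acid-assisted substitution, under which the ester and the aryl benzyl ether should persist.

Step 6
Reactants: 9 3,5-dichloro-4-hydroxybenzaldehyde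
Product: 10 3,5-dichloro-4-(methoxymethoxy)benzaldehyde
Conditions: MOMCl, i-Pr2NEt, CH2Cl2, 0 °C to rt
Reagents that add atoms: chloromethyl methyl ether, COCCl
Why: O-alkylation of the acidic phenol to its MOM acetal, so that the aldehyde meets the ylide as a neutral electrophile and not as an unreactive phenoxide.

Step 7
Reactants: 8 {[3-(benzyloxy)-7-(methoxycarbonyl)dibenzofuran-1-yl]methyl}triphenylphosphonium bromide; 10 3,5-dichloro-4-(methoxymethoxy)benzaldehyde
Product: 12 methyl 3-(benzyloxy)-1-{2-[3,5-dichloro-4-(methoxymethoxy)phenyl]ethenyl}dibenzofuran-7-carboxylate (E/Z mixture), via ylide 11 (not isolated)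
Conditions: K2CO3, 18-crown-6 (cat.), CH2Cl2, reflux
Reagents that add atoms: none
Why: Wittig olefination of a semi-stabilised benzylic ylide under solid carbonate/crown ether conditions, which are mild enough for the methyl ester; the alkene geometry is irrelevant because the bond is saturated in step 12.

Step 8
Reactants: 12 methyl 3-(benzyloxy)-1-{2-[3,5-dichloro-4-(methoxymethoxy)phenyl]ethenyl}dibenzofuran-7-carboxylate
Product: 13 [3-(benzyloxy)-1-{2-[3,5-dichloro-4-(methoxymethoxy)phenyl]ethenyl}dibenzofuran-7-yl]methanol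
Conditions: DIBAL-H, CH2Cl2, −78 to 0 °C; Rochelle salt
Reagents that add atoms: none
Why: Hydride reduction of the aryl ester to the benzylic alcohol, to which aryl chlorides, the MOM acetal, the benzyl ether and the stilbene are inert.

Step 9
Reactants: 13 [3-(benzyloxy)-1-{2-[3,5-dichloro-4-(methoxymethoxy)phenyl]ethenyl}dibenzofuran-7-yl]methanol
Product: 15 {[3-(benzyloxy)-1-{2-[3,5-dichloro-4-(methoxymethoxy)phenyl]ethenyl}dibenzofuran-7-yl]methyl}triphenylphosphonium bromide, via benzylic bromide 14 (not isolated)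
Conditions: CBr4, PPh3, CH2Cl2, 0 °C; then PPh3, toluene, 90 °C
Reagents that add atoms: carbon tetrabromide, BrC(Br)(Br)Br; triphenylphosphine, c1ccc(cc1)P(c1ccccc1)c1ccccc1
Why: Appel bromination under neutral conditions keeps the acid-labile MOM acetal, and SN2 quaternisation of triphenylphosphine by the crude benzylic bromide should let the salt precipitate from toluene away from phosphine oxide and bromoform.

Step 10
Reactants: 16 3,5-dibromo-4-hydroxybenzaldehyde
Product: 17 3,5-dibromo-4-(methoxymethoxy)benzaldehyde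
Conditions: MOMCl, i-Pr2NEt, CH2Cl2, 0 °C to rt
Reagents that add atoms: chloromethyl methyl ether, COCCl
Why: MOM acetal formation on the acidic phenol, for the same reason as in step 6.

Step 11
Reactants: 15 {[3-(benzyloxy)-1-{2-[3,5-dichloro-4-(methoxymethoxy)phenyl]ethenyl}dibenzofuran-7-yl]methyl}triphenylphosphonium bromide; 17 3,5-dibromo-4-(methoxymethoxy)benzaldehyde
Product: 19 3-(benzyloxy)-7-{2-[3,5-dibromo-4-(methoxymethoxy)phenyl]ethenyl}-1-{2-[3,5-dichloro-4-(methoxymethoxy)phenyl]ethenyl}dibenzofuran (mixture of alkene isomers), via ylide 18 (not isolated)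
Conditions: K2CO3, 18-crown-6 (cat.), CH2Cl2, reflux
Reagents that add atoms: none
Why: Second Wittig olefination under the same mild conditions, in which the aryl bromides and chlorides are spectators and all alkene isomers converge in the next step.

Step 12
Reactants: 19 3-(benzyloxy)-7-{2-[3,5-dibromo-4-(methoxymethoxy)phenyl]ethenyl}-1-{2-[3,5-dichloro-4-(methoxymethoxy)phenyl]ethenyl}dibenzofuran
Product: 20 3-(benzyloxy)-7-{2-[3,5-dibromo-4-(methoxymethoxy)phenyl]ethyl}-1-{2-[3,5-dichloro-4-(methoxymethoxy)phenyl]ethyl}dibenzofuran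
Conditions: TsNHNH2 (excess, in portions), NaOAc, THF/H2O, reflux
Reagents that add atoms: none
Why: Diimide reduction, a metal-free concerted transfer of H2 to both stilbene double bonds that should leave C–Br, C–Cl and the benzyl ether untouched, with acetate buffering the sulfinic acid so that the MOM groups stay on.

Step 13
Reactants: 20 3-(benzyloxy)-7-{2-[3,5-dibromo-4-(methoxymethoxy)phenyl]ethyl}-1-{2-[3,5-dichloro-4-(methoxymethoxy)phenyl]ethyl}dibenzofuran
Product: 21 4-{2-[3-(benzyloxy)-1-[2-(3,5-dichloro-4-hydroxyphenyl)ethyl]dibenzofuran-7-yl]ethyl}-2,6-dibromophenol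
Conditions: HCl (aq.), MeOH/THF, 50 °C
Reagents that add atoms: none
Why: Acid-catalysed methanolysis of both MOM acetals, conditions under which the aryl benzyl ether and the aryl halides are stable.

Step 14
Reactants: 21 4-{2-[3-(benzyloxy)-1-[2-(3,5-dichloro-4-hydroxyphenyl)ethyl]dibenzofuran-7-yl]ethyl}-2,6-dibromophenol
Product: 23 bromo-dichloro asterelin A 3-O-benzyl ether (18-membered macrocycle; Br on ring C ortho to its free OH; two Cl on ring D flanking the ether oxygen), via bromodienone 22 (not isolated)
Conditions: controlled-potential electrolysis (ca. +1.0 V vs SCE, glassy-carbon anode, Pt cathode, undivided cell, 2 F/mol), LiClO4, MeOH/CH2Cl2, ca. 1 mM, rt; then Zn dust, AcOH, THF, rt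
Reagents that add atoms: none
Why: Two-electron oxidation at the anode converts the more electron-rich dibromophenol ring of 21 into a phenoxonium ion; the oxygen of the dichlorophenol adds to one of its bromine-bearing ortho carbons to give the aryloxy bromodienone 22, and zinc then removes that bromine reductively so that the ring re-aromatises as the ortho-hydroxy diaryl ether 23. The closest known reaction type is the anodic or thallium(III)-mediated ortho C–O coupling of pairs of o,o'-dihalophenols to isodityrosine-type diaryl ethers, which has been run in macrocyclic settings. The one ring closed is the 18-membered macrocycle, formed by intramolecular attack of a phenol oxygen on a trigonal ring carbon of the cation, a large-ring etherification beyond Baldwin constraints that high dilution should favour over dimerisation. No stereocentre remains, since the only sp3 carbon created (in 22) is flattened again on reduction. The selectivities needed are oxidation of ring C and not of ring D or the benzyloxydibenzofuran, which the lower oxidation potential of the dibromophenol at a controlled anode potential should secure, and O–C instead of C–C coupling at an ortho carbon, which the halogens on all four ortho positions and the alkyl groups on both para positions enforce. Any para-methoxy quinol ether arising from capture of the cation by methanol should revert to 21 under the zinc treatment and so should cost conversion only.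

Step 15
Reactants: 23 bromo-dichloro asterelin A 3-O-benzyl ether
Product: 24 asterelin A
Conditions: H2 (1 atm), 10% Pd/C, NaOAc, MeOH/EtOAc, rt
Reagents that add atoms: none
Why: Palladium-catalysed hydrogenolysis, which with acetate as acid scavenger should cleave the C–Br bond, both C–Cl bonds and the benzylic C–O bond in one operation while the diaryl ether and the dibenzofuran stay intact.

Compound list
1 | 2-bromo-3,5-dimethoxybenzaldehyde | COc1cc(OC)c(Br)c(C=O)c1 | starting material
2 | (2-fluoro-4-(methoxycarbonyl)phenyl)boronic acid (methyl 4-borono-3-fluorobenzoate) | COC(=O)c1ccc(B(O)O)c(F)c1 | starting material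
3 | methyl 3-fluoro-4-(2-formyl-4,6-dimethoxyphenyl)benzoate | COC(=O)c1ccc(-c2c(C=O)cc(OC)cc2OC)c(F)c1 | intermediate
4 | methyl 3-fluoro-4-(2-formyl-4,6-dihydroxyphenyl)benzoate | COC(=O)c1ccc(-c2c(C=O)cc(O)cc2O)c(F)c1 | intermediate
5 | methyl 1-formyl-3-hydroxydibenzofuran-7-carboxylate | COC(=O)c1ccc2c(c1)oc1cc(O)cc(C=O)c12 | intermediate (not isolated)
6 | methyl 3-(benzyloxy)-1-formyldibenzofuran-7-carboxylate | COC(=O)c1ccc2c(c1)oc1cc(OCc3ccccc3)cc(C=O)c12 | intermediate
7 | methyl 3-(benzyloxy)-1-(hydroxymethyl)dibenzofuran-7-carboxylate | COC(=O)c1ccc2c(c1)oc1cc(OCc3ccccc3)cc(CO)c12 | intermediate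
8 | {[3-(benzyloxy)-7-(methoxycarbonyl)dibenzofuran-1-yl]methyl}triphenylphosphonium bromide | COC(=O)c1ccc2c(c1)oc1cc(OCc3ccccc3)cc(C[P+](c3ccccc3)(c3ccccc3)c3ccccc3)c12.[Br-] | intermediate
9 | 3,5-dichloro-4-hydroxybenzaldehyde | O=Cc1cc(Cl)c(O)c(Cl)c1 | starting material
10 | 3,5-dichloro-4-(methoxymethoxy)benzaldehyde | COCOc1c(Cl)cc(C=O)cc1Cl | intermediate
11 | methyl 3-(benzyloxy)-1-[(triphenylphosphoranylidene)methyl]dibenzofuran-7-carboxylate (ylide of 8) | COC(=O)c1ccc2c(c1)oc1cc(OCc3ccccc3)cc(C=P(c3ccccc3)(c3ccccc3)c3ccccc3)c12 | intermediate (not isolated)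
12 | methyl 3-(benzyloxy)-1-{2-[3,5-dichloro-4-(methoxymethoxy)phenyl]ethenyl}dibenzofuran-7-carboxylate (E/Z mixture, geometry not fixed) | COC(=O)c1ccc2c(c1)oc1cc(OCc3ccccc3)cc(C=Cc3cc(Cl)c(OCOC)c(Cl)c3)c12 | intermediate
13 | [3-(benzyloxy)-1-{2-[3,5-dichloro-4-(methoxymethoxy)phenyl]ethenyl}dibenzofuran-7-yl]methanol (E/Z mixture) | OCc1ccc2c(c1)oc1cc(OCc3ccccc3)cc(C=Cc3cc(Cl)c(OCOC)c(Cl)c3)c12 | intermediate
14 | 3-(benzyloxy)-7-(bromomethyl)-1-{2-[3,5-dichloro-4-(methoxymethoxy)phenyl]ethenyl}dibenzofuran (E/Z mixture) | BrCc1ccc2c(c1)oc1cc(OCc3ccccc3)cc(C=Cc3cc(Cl)c(OCOC)c(Cl)c3)c12 | intermediate (not isolated)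
15 | {[3-(benzyloxy)-1-{2-[3,5-dichloro-4-(methoxymethoxy)phenyl]ethenyl}dibenzofuran-7-yl]methyl}triphenylphosphonium bromide (E/Z mixture) | [Br-].c1ccc(cc1)[P+](c1ccccc1)(c1ccccc1)Cc1ccc2c(c1)oc1cc(OCc3ccccc3)cc(C=Cc3cc(Cl)c(OCOC)c(Cl)c3)c12 | intermediate
16 | 3,5-dibromo-4-hydroxybenzaldehyde | O=Cc1cc(Br)c(O)c(Br)c1 | starting material
17 | 3,5-dibromo-4-(methoxymethoxy)benzaldehyde | COCOc1c(Br)cc(C=O)cc1Br | intermediate
18 | ylide of 15 (triphenylphosphoranylidene-methyl group at C7) | c1ccc(cc1)P(c1ccccc1)(c1ccccc1)=Cc1ccc2c(c1)oc1cc(OCc3ccccc3)cc(C=Cc3cc(Cl)c(OCOC)c(Cl)c3)c12 | intermediate (not isolated)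
19 | 3-(benzyloxy)-7-{2-[3,5-dibromo-4-(methoxymethoxy)phenyl]ethenyl}-1-{2-[3,5-dichloro-4-(methoxymethoxy)phenyl]ethenyl}dibenzofuran (mixture of alkene isomers) | COCOc1c(Br)cc(C=Cc2ccc3c(c2)oc2cc(OCc4ccccc4)cc(C=Cc4cc(Cl)c(OCOC)c(Cl)c4)c23)cc1Br | intermediate
20 | 3-(benzyloxy)-7-{2-[3,5-dibromo-4-(methoxymethoxy)phenyl]ethyl}-1-{2-[3,5-dichloro-4-(methoxymethoxy)phenyl]ethyl}dibenzofuran | COCOc1c(Br)cc(CCc2ccc3c(c2)oc2cc(OCc4ccccc4)cc(CCc4cc(Cl)c(OCOC)c(Cl)c4)c23)cc1Br | intermediate
21 | 4-{2-[3-(benzyloxy)-1-[2-(3,5-dichloro-4-hydroxyphenyl)ethyl]dibenzofuran-7-yl]ethyl}-2,6-dibromophenol (seco bis-phenol) | Oc1c(Br)cc(CCc2ccc3c(c2)oc2cc(OCc4ccccc4)cc(CCc4cc(Cl)c(O)c(Cl)c4)c23)cc1Br | intermediate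
22 | macrocyclic 6-aryloxy-2,6-dibromocyclohexa-2,4-dienone (ring C as dienone, racemic at its sp3 carbon, 3-O-benzyl) | c1ccc(cc1)COc1cc2c3c(c1)oc1cc(ccc13)CCC1=CC(Br)(Oc4c(Cl)cc(cc4Cl)CC2)C(=O)C(Br)=C1 | intermediate (not isolated)
23 | bromo-dichloro asterelin A 3-O-benzyl ether | c1ccc(cc1)COc1cc2c3c(c1)oc1cc(ccc13)CCc1cc(Br)c(O)c(c1)Oc1c(Cl)cc(cc1Cl)CC2 | intermediate
24 | asterelin A | Oc1cc2c3c(c1)oc1cc(ccc13)CCc1ccc(O)c(c1)Oc1ccc(cc1)CC2 | target

Total step count: 15. Longest linear sequence: 13 (steps 1–5, 7–9, 11–15).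

Steps most likely to fail

Step 14. Ring closure may be outrun by intermolecular coupling to dimers and oligomers or by solvent capture of the phenoxonium ion, and the oxidation may start at the wrong phenol. The fallback gives up oxidative coupling: the diaryl ether is made first and the macrocycle is closed at the C7 bridge. It sets out from 8. Methyl 3-hydroxy-4-methoxybenzoate and 4-fluorobenzaldehyde (K2CO3, DMF, 120 °C, SNAr) would give methyl 3-(4-formylphenoxy)-4-methoxybenzoate F1. Wittig reaction of 8 with it (K2CO3, 18-crown-6, CH2Cl2) would give the stilbene diester F2, and diimide reduction the bibenzyl diester F3. DIBAL-H would then give the diol F4 and MnO2 the dialdehyde F5. Intramolecular McMurry coupling (TiCl4, Zn, THF, reflux, slow addition) would close the 18-membered ring as the macrocyclic stilbene F6. Hydrogenation over Pd/C would saturate the alkene and remove the benzyl group to give asterelin A ring-C methyl ether F7, and BBr3 would cleave the last ether, so that the fallback comes back to the route at 24.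

Step 3. Displacement of fluoride at a ring carbon without ortho or para activation may be slow, and the methyl ester or the aldehyde may be attacked at the temperature required. The fallback replaces SNAr by metal-catalysed C–O coupling and sets out from 1. Suzuki coupling with commercial (2-chloro-4-(methoxycarbonyl)phenyl)boronic acid (COC(=O)c1ccc(B(O)O)c(Cl)c1), selective for the bromide of 1, would give methyl 3-chloro-4-(2-formyl-4,6-dimethoxyphenyl)benzoate F8. BBr3 would give methyl 3-chloro-4-(2-formyl-4,6-dihydroxyphenyl)benzoate F9. Intramolecular palladium-catalysed aryl ether formation (Pd(OAc)2, t-BuXPhos, K3PO4, toluene, 100 °C) would give 5, which is benzylated as in step 3, so that the fallback comes back to the route at 6.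

Step 15. Hydrogenolysis of the two hindered C–Cl bonds may stall through halide poisoning of the heterogeneous catalyst, or the benzyl ether may be left in place. The fallback separates the two tasks and sets out from 23. Homogeneous palladium-catalysed hydride transfer (PdCl2(dppf), NaBH4, TMEDA, THF, rt) would remove bromine and both chlorines to give asterelin A 3-O-benzyl ether F10. Hydrogenolysis of this halide-free ether (H2, Pd/C, EtOAc) then comes back to the route at 24.

Further compounds
F1 | step 14 | methyl 3-(4-formylphenoxy)-4-methoxybenzoate | COC(=O)c1ccc(OC)c(Oc2ccc(C=O)cc2)c1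
F2 | step 14 | methyl 3-(benzyloxy)-1-{2-[4-(2-methoxy-5-(methoxycarbonyl)phenoxy)phenyl]ethenyl}dibenzofuran-7-carboxylate (E/Z mixture) | COC(=O)c1ccc2c(c1)oc1cc(OCc3ccccc3)cc(C=Cc3ccc(Oc4cc(C(=O)OC)ccc4OC)cc3)c12
F3 | step 14 | methyl 3-(benzyloxy)-1-{2-[4-(2-methoxy-5-(methoxycarbonyl)phenoxy)phenyl]ethyl}dibenzofuran-7-carboxylate | COC(=O)c1ccc2c(c1)oc1cc(OCc3ccccc3)cc(CCc3ccc(Oc4cc(C(=O)OC)ccc4OC)cc3)c12
F4 | step 14 | [3-(benzyloxy)-1-{2-[4-(5-(hydroxymethyl)-2-methoxyphenoxy)phenyl]ethyl}dibenzofuran-7-yl]methanol | OCc1ccc2c(c1)oc1cc(OCc3ccccc3)cc(CCc3ccc(Oc4cc(CO)ccc4OC)cc3)c12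
F5 | step 14 | 3-(benzyloxy)-1-{2-[4-(5-formyl-2-methoxyphenoxy)phenyl]ethyl}dibenzofuran-7-carbaldehyde | O=Cc1ccc2c(c1)oc1cc(OCc3ccccc3)cc(CCc3ccc(Oc4cc(C=O)ccc4OC)cc3)c12
F6 | step 14 | macrocyclic stilbene: 3-O-benzyl ring-C O-methyl asterelin A with a C=C in the C7 bridge (geometry not fixed) | c1ccc(cc1)COc1cc2c3c(c1)oc1cc(ccc13)C=Cc1ccc(OC)c(c1)Oc1ccc(cc1)CC2
F7 | step 14 | asterelin A ring-C methyl ether | Oc1cc2c3c(c1)oc1cc(ccc13)CCc1ccc(OC)c(c1)Oc1ccc(cc1)CC2
F8 | step 3 | methyl 3-chloro-4-(2-formyl-4,6-dimethoxyphenyl)benzoate | COC(=O)c1ccc(-c2c(C=O)cc(OC)cc2OC)c(Cl)c1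
F9 | step 3 | methyl 3-chloro-4-(2-formyl-4,6-dihydroxyphenyl)benzoate | COC(=O)c1ccc(-c2c(C=O)cc(O)cc2O)c(Cl)c1
F10 | step 15 | asterelin A 3-O-benzyl ether | c1ccc(cc1)COc1cc2c3c(c1)oc1cc(ccc13)CCc1ccc(O)c(c1)Oc1ccc(cc1)CC2
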